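(The numbers in the tables are simulated for substances that don't exist, and the scatter is random.)

Count what the enzyme makes.

| setting | elm | alder | flask |
|---|---|---|---|
| starting material | 0.050 M | 0.025 M | 0.050 M |
| capture agent | 1 mM | 1 mM | 1.00 mM |
| enzyme | 10 µM | 10 µM | 10 µM |
| remark | the very flask that is asked about, followed so far | run made earlier |  |
| time |  |  | 2.0 h |

| elm: time / min | elm: target / % | alder: time / min | alder: target / % |
|---|---|---|---|
| 20.0 | 35 | 1.00 | 55 |
| 40.0 | 35 | 2.00 | 61 |
| 50.0 | 34 | 5.00 | 65 |
| 80.0 | 35 | 12.0 | 65 |

(standard deviation of a reading: 1.5 percentage points)

- south-west: at 2.0 h take out 90% of the target then present, then wait 2.0 h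
- west: at 2.0 h add starting material, 50.0% of the amount charged, then wait 2.0 h
- north-west: change nothing and wait 2.0 h more
- south-east: at 2.0 h add enzyme, 50.0% of the amount charged, then wait 2.0 h

* target, in percent of the starting material first charged, at 2.0 h
* what to do for the largest gain in target; "none" if nothing gains more than 2 percentage points (south-west / west / north-west / south-east / none)
* target present, with what was taken out counted in, in percent of the starting material first charged, after west
* target present, with what was taken out counted in, in percent of the starting material first charged, after south-east

- target taken out counts as made
- what was read earlier has a scatter of 1.5 percentage points, one standard deviation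
- additions bring no volume worth counting

Elm has stood at about 34.8% since 20.0 min, with 65.2% of its charge unmade. Alder, on half that charge, stands at 65.0%. The percentages differ, so carry something else: target made per enzyme charged, read on elm as 1740, the capacity (a total turnover number). Alder reads 1630, a little lower.

The flask asked about is elm, so my reckoning for now is 34.8%. Waiting, feeding starting material or taking out target adds no enzyme, so I expect no gain from them. Fresh enzyme brings fresh capacity, and you can bracket what it gives.

Lowest case, added enzyme makes nothing: 34.8%

Highest case, elm's capacity: plateau + added share × capacity × enzyme ÷ charge = 52.1%

Now put that answer back in. It leaves 47.9% of the charge unmade, close to alder's charge, which is 50.0% of this one. So go round again with alder's capacity: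

Tightened estimate, not a bound: 51.0%

The forecast gives 35% for now, south-east as best, 35% after west and 52% after south-east, which lies above my tightened estimate and about at my highest case. Its grounds: “The enzyme looks dead rather than held back by equilibrium.”

The flask gives 34.6%, with south-east best at 16 percentage points gained, 34.6% after west and 50.3% after south-east, just under my tightened estimate and under my highest case.

    starting material + enzyme ⇌ complex (K = 42.0 L mol⁻¹, k = 28000 L mol⁻¹ s⁻¹)
    complex ⇌ enzyme + target (K = 0.160 M, k = 9600 min⁻¹)
    capture agent + complex → trapped intermediate (k = 5300 L mol⁻¹ min⁻¹)
    enzyme → spent catalyst (k = 0.0540 min⁻¹)

In this flask, 99.3% of the catalyst stands as trapped intermediate and 0.733% as spent catalyst, and the first enzyme charge made 1730 per enzyme. A neighbouring flask, the same but charged with 4.0 × 10⁻⁵ M of enzyme, is where the capacity parts from the result. Capacity times its enzyme gives 139% of the charge, more than was charged. That flask gives 86.5%, or 1080 per enzyme, with 13.4% of the starting material left.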